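**Retrosynthetic overview**

1. Target ⇒ (O-demethylation of ester and aryl ether) ⇒ B-alkyl Suzuki–Miyaura disconnection of the side-chain CH2–C(Me)= bond into a 2-vinyl-7-oxanorbornane and an aryl (E)-alkenyl iodide.
2. Aryl alkenyl iodide ⇒ syn-hydrozirconation/iodination of a 2-butynyl arene ⇒ benzylic bromide + propynyl metal.
3. Vinyl oxanorbornane ⇒ acyclic (S)-γ-hydroxy ketone carrying an (E)-allylsilane. Both rings close in one operation: first the oxolane ring (hemiketal → cyclic oxocarbenium ion, C–O), then the cyclohexane ring (allylsilane attack on that ion, C–C).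
4. Allylsilane ⇒ cross-metathesis with allyltrimethylsilane ⇒ Ir-catalysed enantioselective tert-prenylation of 5-hydroxypentan-2-one with 1,1-dimethylallene. This carbinol centre controls the other two stereocentres.

Assumptions: the SEGPHOS antipode in step 1 is the one that delivers the (S)-carbinol, fixed by a Mosher ester analysis on the first run. Methyl 3-(bromomethyl)-4-methoxybenzoate and the THF solutions of prop-1-ynylmagnesium bromide and 9-BBN are bought.

**Route**

Step 1
Reactants: 1 5-hydroxypentan-2-one; 2 3-methylbuta-1,2-diene (1,1-dimethylallene)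
Product: 4 (5S)-5-hydroxy-6,6-dimethyloct-7-en-2-one, via 4-oxopentanal 3 (not isolated)
Conditions: [Ir(cod)Cl]2 (2.5 mol%), SEGPHOS (5 mol%), 4-cyano-3-nitrobenzoic acid (10 mol%), Cs2CO3 (20 mol%), 2 (3 equiv), toluene, 60 °C, sealed tube
Reagents that add atoms: none
Why: Krische iridium-catalysed carbonyl tert-prenylation (reverse prenylation) by transfer hydrogenation from the alcohol oxidation level: the primary alcohol is dehydrogenated to aldehyde 3, the iridium hydride converts the allene into a 1,1-dimethylallyl–iridium species that adds to 3 through its substituted terminus in a closed chair transition state in which the SEGPHOS ligand sets the carbinol centre as S (typically ≥90% ee), and the methyl ketone is left alone because only the aldehyde is allylated at a useful rate.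

Step 2
Reactants: 4 (5S)-5-hydroxy-6,6-dimethyloct-7-en-2-one; 5 allyltrimethylsilane
Product: 6 (5S,7E)-5-hydroxy-6,6-dimethyl-9-(trimethylsilyl)non-7-en-2-one
Conditions: Hoveyda–Grubbs II (5 mol%), 5 (4 equiv), CH2Cl2, 40 °C
Reagents that add atoms: none
Why: Olefin cross-metathesis between a type III olefin (vinyl on a quaternary carbon, which cannot homodimerise) and an excess of the type I partner 5, driven by loss of ethene, gives the allylsilane as the E isomer for steric reasons, while the free hydroxy ketone is tolerated by the ruthenium carbene and the carbinol centre is not involved.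

Step 3
Reactants: 6 (5S,7E)-5-hydroxy-6,6-dimethyl-9-(trimethylsilyl)non-7-en-2-one
Product: 8 (1R,2S,4S)-2-ethenyl-1,3,3-trimethyl-7-oxabicyclo[2.2.1]heptane, via oxocarbenium ion 7 (not isolated)
Conditions: TMSOTf (0.2 equiv), 4 Å MS, CH2Cl2, −78 → −30 °C
Reagents that add atoms: none
Why: Proposed new method: the γ-hydroxy ketone closes to its five-membered hemiketal and TMSOTf ionises it to the cyclic oxocarbenium ion 7 (oxolane ring, C–O bond), whose cationic carbon is then attacked by the γ-carbon of the (E)-allylsilane on the pseudo-axial C-2 side chain in an anti-SE2' process with loss of the silyl group (cyclohexane ring, C–C bond); the two-atom tether allows attack only on the face syn to the side chain, which fixes the methyl-bearing bridgehead as 1R from the S carbinol (now 4S), and the alkene is expected to react in the synclinal, exo orientation that keeps it away from the concave face under the CH2–CH2 bridge, which places the vinyl group exo (2S); the closest known reactions are intramolecular Sakurai (silyl-modified Sakurai/Prins) cyclisations of allylsilanes onto cyclic oxocarbenium ions and the Molander annulation of 1,4-dicarbonyl compounds, which builds oxa-bridged bicycles through the same five-membered oxocarbenium ions.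

Step 4
Reactants: 9 methyl 3-(bromomethyl)-4-methoxybenzoate; 10 prop-1-yn-1-ylmagnesium bromide
Product: 12 methyl 3-(but-2-yn-1-yl)-4-methoxybenzoate, via prop-1-ynylzinc bromide 11 (not isolated)
Conditions: 10 (1.3 equiv, 0.5 M in THF), ZnBr2 (1.4 equiv), THF, 0 °C; then 9, Pd(DPEphos)Cl2 (3 mol%), THF, rt
Reagents that add atoms: none
Why: Negishi cross-coupling: transmetalation of the Grignard reagent to the alkynylzinc 11 makes it inert towards the methyl ester, and palladium couples it with the benzylic bromide by oxidative addition, transmetalation and reductive elimination without propargyl–allenyl isomerisation.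

Step 5
Reactants: 12 methyl 3-(but-2-yn-1-yl)-4-methoxybenzoate; 13 chlorobis(cyclopentadienyl)hydridozirconium (Schwartz reagent)
Product: 15 methyl 3-[(2E)-3-iodobut-2-en-1-yl]-4-methoxybenzoate, via alkenylzirconocene chloride 14 (not isolated)
Conditions: 13 (1.5 equiv), THF, rt, 2 h; then I2 (1.6 equiv), 0 °C
Reagents that add atoms: iodine, II
Why: Schwartz hydrozirconation is a syn addition in which, with a small excess of reagent, zirconium settles on the less hindered methyl-bearing alkyne carbon, and iodinolysis of the C–Zr bond with retention gives the (E)-2-iodoalkene (iodine trans to the benzylic CH2) before the slow reduction of the ester can compete.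

Step 6
Reactants: 8 (1R,2S,4S)-2-ethenyl-1,3,3-trimethyl-7-oxabicyclo[2.2.1]heptane; 16 9-borabicyclo[3.3.1]nonane (9-BBN); 15 methyl 3-[(2E)-3-iodobut-2-en-1-yl]-4-methoxybenzoate
Product: 18 methyl 4-methoxy-3-{(2E)-3-methyl-5-[(1R,2S,4S)-1,3,3-trimethyl-7-oxabicyclo[2.2.1]heptan-2-yl]pent-2-en-1-yl}benzoate, via alkylborane 17 (not isolated)
Conditions: 16 (1.3 equiv), THF, rt; then 15, Pd(dppf)Cl2 (5 mol%), AsPh3 (10 mol%), Cs2CO3 (3 equiv), DMF/H2O, rt
Reagents that add atoms: none
Why: Anti-Markovnikov hydroboration of the only alkene of 8 with 9-BBN followed by B-alkyl Suzuki–Miyaura coupling with the alkenyl iodide, which proceeds with retention of the E geometry under mild aqueous base that leaves the methyl ester and the three ring stereocentres untouched.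

Step 7
Reactants: 18 methyl 4-methoxy-3-{(2E)-3-methyl-5-[(1R,2S,4S)-1,3,3-trimethyl-7-oxabicyclo[2.2.1]heptan-2-yl]pent-2-en-1-yl}benzoate
Product: 19 4-hydroxy-3-{(2E)-3-methyl-5-[(1R,2S,4S)-1,3,3-trimethyl-7-oxabicyclo[2.2.1]heptan-2-yl]pent-2-en-1-yl}benzoic acid (CNP0422247.1)
Conditions: NaSEt (8 equiv), DMF, 110 °C; then 1 M HCl
Reagents that add atoms: none
Why: Thiolate SN2 dealkylation removes both the ester methyl and the aryl ether methyl as ethyl methyl sulfide under non-acidic conditions that spare the acid-sensitive oxanorbornane and the trisubstituted alkene, and acidification then gives the hydroxy acid with no stereocentre affected.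

**Compound list**

1 | 5-hydroxypentan-2-one | CC(=O)CCCO | starting material
2 | 3-methylbuta-1,2-diene | CC(C)=C=C | starting material
3 | 4-oxopentanal (not isolated) | CC(=O)CCC=O | intermediate
4 | (5S)-5-hydroxy-6,6-dimethyloct-7-en-2-one | CC(=O)CC[C@H](O)C(C)(C)C=C | intermediate
5 | allyltrimethylsilane | C=CC[Si](C)(C)C | starting material
6 | (5S,7E)-5-hydroxy-6,6-dimethyl-9-(trimethylsilyl)non-7-en-2-one | CC(=O)CC[C@H](O)C(C)(C)/C=C/C[Si](C)(C)C | intermediate
7 | (2S)-5-methyl-2-[(3E)-2-methyl-5-(trimethylsilyl)pent-3-en-2-yl]-3,4-dihydro-2H-furan-1-ium triflate (not isolated) | CC1=[O+][C@@H](CC1)C(C)(C)/C=C/C[Si](C)(C)C.[O-]S(=O)(=O)C(F)(F)F | intermediate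
8 | (1R,2S,4S)-2-ethenyl-1,3,3-trimethyl-7-oxabicyclo[2.2.1]heptane | C=C[C@H]1C(C)(C)[C@@H]2CC[C@@]1(C)O2 | intermediate
9 | methyl 3-(bromomethyl)-4-methoxybenzoate | COC(=O)c1ccc(OC)c(CBr)c1 | starting material
10 | prop-1-yn-1-ylmagnesium bromide | CC#C[Mg]Br | starting material
11 | prop-1-yn-1-ylzinc bromide (not isolated) | CC#C[Zn]Br | intermediate
12 | methyl 3-(but-2-yn-1-yl)-4-methoxybenzoate | COC(=O)c1ccc(OC)c(CC#CC)c1 | intermediate
13 | chlorobis(cyclopentadienyl)hydridozirconium (Schwartz reagent) | [H][Zr](Cl)(C1C=CC=C1)C1C=CC=C1 | starting material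
14 | methyl 3-[(2E)-3-(chlorozirconocenyl)but-2-en-1-yl]-4-methoxybenzoate (not isolated) | COC(=O)c1ccc(OC)c(C/C=C(\C)[Zr](Cl)(C2C=CC=C2)C2C=CC=C2)c1 | intermediate
15 | methyl 3-[(2E)-3-iodobut-2-en-1-yl]-4-methoxybenzoate | COC(=O)c1ccc(OC)c(C/C=C(\C)I)c1 | intermediate
16 | 9-borabicyclo[3.3.1]nonane (9-BBN) | B1C2CCCC1CCC2 | starting material
17 | 9-{2-[(1R,2S,4S)-1,3,3-trimethyl-7-oxabicyclo[2.2.1]heptan-2-yl]ethyl}-9-borabicyclo[3.3.1]nonane (not isolated) | C1CC2CCCC(C1)B2CC[C@H]1C(C)(C)[C@@H]2CC[C@@]1(C)O2 | intermediate
18 | methyl 4-methoxy-3-{(2E)-3-methyl-5-[(1R,2S,4S)-1,3,3-trimethyl-7-oxabicyclo[2.2.1]heptan-2-yl]pent-2-en-1-yl}benzoate | C/C(=C\Cc1cc(C(=O)OC)ccc1OC)CC[C@H]1C(C)(C)[C@@H]2CC[C@@]1(C)O2 | intermediate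
19 | 4-hydroxy-3-{(2E)-3-methyl-5-[(1R,2S,4S)-1,3,3-trimethyl-7-oxabicyclo[2.2.1]heptan-2-yl]pent-2-en-1-yl}benzoic acid | C/C(=C\Cc1cc(C(=O)O)ccc1O)CC[C@H]1C(C)(C)[C@@H]2CC[C@@]1(C)O2 | target

**Step count**

Total steps: 7. Longest linear sequence: 5 (steps 1, 2, 3, 6, 7).

**Steps most likely to fail**

The step most likely to fail is step 3. The ring system has not been closed this way before. Protodesilylation, Prins closure through the other alkene carbon to an 8-oxabicyclo[3.2.1]octane, loss of ee by 2-oxonia-Cope rearrangement, or formation of the endo-vinyl epimer can all intervene. The fallback sets out from 6 and comes back at 8, and it closes the rings one after the other instead of together. Fluoride (TBAF, THF, 0 °C) triggers the intramolecular allylation of the ketone by the allylsilane through a chair-like transition state with the C-1 oxygen and the new vinyl group equatorial and hence cis. This gives (1S,3S)-3-ethenyl-2,2,4-trimethylcyclohexane-1,4-diol F1 (either C-4 epimer serves). A catalytic sulfonic acid (CSA, CH2Cl2, 0 °C) then ionises the tertiary alcohol so that the secondary hydroxyl closes the oxygen bridge across the ring, as in the terpin-to-1,4-cineole cyclodehydration, to give 8.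

Second is step 2, because the vinyl group of 4 sits on a quaternary carbon next to a free carbinol and may not enter the metathesis cycle at a useful rate. The fallback sets out from 1 and comes back at 8. It abandons prenylation and metathesis and brings the allyl metal in with the carbonyl addition. Compound 1 is oxidised (TEMPO, PhI(OAc)2, CH2Cl2) to 3, which is now isolated. Platinum-catalysed enantioselective 1,2-diboration of 4-methylpenta-1,3-diene with bis(pinacolato)diboron (Pt(dba)3, TADDOL-derived phosphonite, THF, 60 °C) gives 2,2'-[(2S)-4-methylpent-3-ene-1,2-diyl]bis(4,4,5,5-tetramethyl-1,3,2-dioxaborolane) F2. Its secondary allylboronate adds to the aldehyde of 3 (not to the ketone) through a chair transition state at the dimethyl-substituted terminus with 1,3-chirality transfer. This gives (5S,7E)-5-hydroxy-6,6-dimethyl-9-(4,4,5,5-tetramethyl-1,3,2-dioxaborolan-2-yl)non-7-en-2-one F3, the boron analogue of 6. F3 is then cyclised under the conditions of step 3, with the allylboronate in the role of the allylsilane, to give 8.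

Third is step 5. The regioselectivity of the hydrozirconation (methyl against benzylic CH2) may be no better than about 9:1, and the ester is slowly reduced by the reagent. The fallback sets out from 8 and comes back at 18. It brings in the trisubstituted alkene with its geometry already fixed and attaches the arene last. Compound 8 is hydroborated to 17 as in step 6 and coupled (Pd(dppf)Cl2, Cs2CO3) with (E)-3-iodobut-2-en-1-ol, which is made by stannylcupration–iodination of but-2-yn-1-ol. This gives (2E)-3-methyl-5-[(1R,2S,4S)-1,3,3-trimethyl-7-oxabicyclo[2.2.1]heptan-2-yl]pent-2-en-1-ol F4. Methyl chloroformate and pyridine give methyl (2E)-3-methyl-5-[(1R,2S,4S)-1,3,3-trimethyl-7-oxabicyclo[2.2.1]heptan-2-yl]pent-2-en-1-yl carbonate F5. Palladium(0)-catalysed allyl–aryl coupling of F5 with commercial [2-methoxy-5-(methoxycarbonyl)phenyl]boronic acid, which attacks the unsubstituted allyl terminus and keeps the E alkene, gives 18.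

**Further compounds**

F1 | step 3 | (1S,3S)-3-ethenyl-2,2,4-trimethylcyclohexane-1,4-diol (C-4 epimers) | C=C[C@H]1C(C)(C)[C@@H](O)CCC1(C)O
F2 | step 2 | 2,2'-[(2S)-4-methylpent-3-ene-1,2-diyl]bis(4,4,5,5-tetramethyl-1,3,2-dioxaborolane) | CC(C)=C[C@H](CB1OC(C)(C)C(C)(C)O1)B1OC(C)(C)C(C)(C)O1
F3 | step 2 | (5S,7E)-5-hydroxy-6,6-dimethyl-9-(4,4,5,5-tetramethyl-1,3,2-dioxaborolan-2-yl)non-7-en-2-one | CC(=O)CC[C@H](O)C(C)(C)/C=C/CB1OC(C)(C)C(C)(C)O1
F4 | step 5 | (2E)-3-methyl-5-[(1R,2S,4S)-1,3,3-trimethyl-7-oxabicyclo[2.2.1]heptan-2-yl]pent-2-en-1-ol | C/C(=C\CO)CC[C@H]1C(C)(C)[C@@H]2CC[C@@]1(C)O2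
F5 | step 5 | methyl (2E)-3-methyl-5-[(1R,2S,4S)-1,3,3-trimethyl-7-oxabicyclo[2.2.1]heptan-2-yl]pent-2-en-1-yl carbonate | C/C(=C\COC(=O)OC)CC[C@H]1C(C)(C)[C@@H]2CC[C@@]1(C)O2
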